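**Assumption:** eugenin (5-hydroxy-7-methoxy-2-methylchromone, CAS 480-34-2) is bought as a catalogue chemical. The single stereocentre of the target is 3R and is bought in (R)-propylene oxide.

## Retrosynthetic overview

1. Last bond: isochromanone C5–CH2, made by Friedel–Crafts hydroxyalkylation and ionic hydrogenation between the (R)-isochromanone (one free aromatic position) and 6-formyleugenin.
2. 6-Formyleugenin comes from eugenin by formylation ortho to the free 5-OH.
3. The resorcinol ring of the isochromanone is built by a Diels–Alder/retro-Diels–Alder (Alder–Rickert, loss of ethylene) reaction of an ynoate with a 1,3-bis(silyloxy)cyclohexadiene; the δ-lactone closes directly afterwards.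
4. The ynoate comes from ethyl propiolate and (R)-propylene oxide; the diene from 2-methylcyclohexane-1,3-dione.
5. Ring order: chromone bought; isochromanone benzene ring (cycloaddition); δ-lactone; union of the two halves.

## Route

Step 1
Reactants: 1 ethyl propiolate; 2 (R)-propylene oxide
Product: 3 ethyl (R)-5-hydroxyhex-2-ynoate
Conditions: n-BuLi, THF, −78 °C; BF3·OEt2; then 2, −78 °C; 1 M HCl quench
Reagents that add atoms: none
Why: The lithium acetylide of 1, with BF3 activation (Yamaguchi–Hirao alkynylation), opens the epoxide by SN2 attack at the unsubstituted CH2, so the C–O stereocentre of 2 is carried over untouched as the (R)-carbinol.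

Step 2
Reactants: 4 2-methylcyclohexane-1,3-dione
Product: 5 2-methyl-1,3-bis(trimethylsilyloxy)cyclohexa-1,3-diene
Conditions: TMSOTf (2.2 equiv), Et3N (2.6 equiv), Et2O, 0 °C → rt; separate the salt layer, distil
Reagents that add atoms: trimethylsilyl trifluoromethanesulfonate, C[Si](C)(C)OS(=O)(=O)C(F)(F)F
Why: Double O-silylation of the 1,3-dione (silyl enol ether formation, then γ-deprotonation of the silylated vinylogous ester) gives the 1,3-dioxygenated cyclic diene; no stereocentre is involved.

Step 3
Reactants: 3 ethyl (R)-5-hydroxyhex-2-ynoate; 5 2-methyl-1,3-bis(trimethylsilyloxy)cyclohexa-1,3-diene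
Product: 10 (R)-6,8-dihydroxy-3,7-dimethylisochroman-1-one, via TMS ether 6 (not isolated), via bicyclo[2.2.2]octadiene adduct 7 (not isolated), via silylated benzoate 8 (not isolated), via hydroxy ester 9 (not isolated)
Conditions: BSA (1.2 equiv), CH2Cl2, rt, evaporate; 5 (2 equiv), neat, sealed tube, 140 → 180 °C; then 2 M HCl, THF, rt; then TsOH (cat.), PhMe, 80 °C
Reagents that add atoms: none
Why: With the alcohol masked as its TMS ether, the bis(silyloxy)diene adds to the ynoate in a regioselective Diels–Alder reaction (unsubstituted diene terminus to the ynoate β-carbon), the adduct loses ethylene by retro-Diels–Alder (Alder–Rickert) to give the β-resorcylate ring, and acid removes the silyl groups and closes the lactone by acyl substitution, which does not touch the (R)-centre.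

Step 4
Reactants: 11 eugenin (5-hydroxy-7-methoxy-2-methylchromone)
Product: 12 5-hydroxy-7-methoxy-2-methyl-4-oxo-4H-chromene-6-carbaldehyde
Conditions: Cl2CHOMe (1.5 equiv), TiCl4 (3 equiv), CH2Cl2, 0 °C → rt; then 1 M HCl
Reagents that add atoms: dichloromethyl methyl ether, COC(Cl)Cl; water, O
Why: Rieche formylation, in which the titanium phenoxide of the 5-OH steers the electrophile to its only free ortho carbon C6 (the position where 5-hydroxy-7-alkoxychromones also take up iodine), and hydrolysis of the α-chloro ether gives the aldehyde.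

Step 5
Reactants: 10 (R)-6,8-dihydroxy-3,7-dimethylisochroman-1-one; 12 5-hydroxy-7-methoxy-2-methyl-4-oxo-4H-chromene-6-carbaldehyde
Product: 14 (3R)-6,8-dihydroxy-5-[(5-hydroxy-7-methoxy-2-methyl-4-oxo-4H-chromen-6-yl)methyl]-3,7-dimethylisochroman-1-one (CNP0180307.1), via diarylmethanol 13 (not isolated)
Conditions: 10 (1.5 equiv), TFA/CH2Cl2 1:3, 0 °C → rt; then Et3SiH (2 equiv), 0 °C → rt
Reagents that add atoms: none
Why: Friedel–Crafts hydroxyalkylation at C5 of 10, its only unsubstituted ring carbon and ortho/para to both OH groups, gives a doubly benzylic carbinol that ionises in TFA and is reduced by Et3SiH (ionic hydrogenation) to the CH2 bridge; the carbinol centre is transient and C3 is not involved.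

## Compound list

1 | ethyl propiolate | C#CC(=O)OCC | starting material
2 | (R)-propylene oxide ((R)-2-methyloxirane) | C[C@@H]1CO1 | starting material
3 | ethyl (R)-5-hydroxyhex-2-ynoate | CCOC(=O)C#CC[C@@H](C)O | intermediate
4 | 2-methylcyclohexane-1,3-dione | CC1C(=O)CCCC1=O | starting material
5 | 2-methyl-1,3-bis(trimethylsilyloxy)cyclohexa-1,3-diene | CC1=C(O[Si](C)(C)C)CCC=C1O[Si](C)(C)C | intermediate
6 | ethyl (R)-5-(trimethylsilyloxy)hex-2-ynoate | CCOC(=O)C#CC[C@@H](C)O[Si](C)(C)C | intermediate (not isolated)
7 | ethyl 6-methyl-1,5-bis(trimethylsilyloxy)-3-[(2R)-2-(trimethylsilyloxy)propyl]bicyclo[2.2.2]octa-2,5-diene-2-carboxylate (both bridgehead diastereomers) | CCOC(=O)C1=C(C[C@@H](C)O[Si](C)(C)C)C2CCC1(O[Si](C)(C)C)C(C)=C2O[Si](C)(C)C | intermediate (not isolated)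
8 | ethyl 3-methyl-2,4-bis(trimethylsilyloxy)-6-[(2R)-2-(trimethylsilyloxy)propyl]benzoate | CCOC(=O)c1c(C[C@@H](C)O[Si](C)(C)C)cc(O[Si](C)(C)C)c(C)c1O[Si](C)(C)C | intermediate (not isolated)
9 | ethyl 2,4-dihydroxy-6-[(2R)-2-hydroxypropyl]-3-methylbenzoate | CCOC(=O)c1c(C[C@@H](C)O)cc(O)c(C)c1O | intermediate (not isolated)
10 | (R)-6,8-dihydroxy-3,7-dimethylisochroman-1-one | C[C@@H]1Cc2cc(O)c(C)c(O)c2C(=O)O1 | intermediate
11 | eugenin (5-hydroxy-7-methoxy-2-methylchromone) | COc1cc2oc(C)cc(=O)c2c(O)c1 | starting material
12 | 5-hydroxy-7-methoxy-2-methyl-4-oxo-4H-chromene-6-carbaldehyde | COc1cc2oc(C)cc(=O)c2c(O)c1C=O | intermediate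
13 | (3R)-6,8-dihydroxy-5-[hydroxy(5-hydroxy-7-methoxy-2-methyl-4-oxo-4H-chromen-6-yl)methyl]-3,7-dimethylisochroman-1-one (both carbinol epimers) | COc1cc2oc(C)cc(=O)c2c(O)c1C(O)c1c(O)c(C)c(O)c2c1C[C@@H](C)OC2=O | intermediate (not isolated)
14 | (3R)-6,8-dihydroxy-5-[(5-hydroxy-7-methoxy-2-methyl-4-oxo-4H-chromen-6-yl)methyl]-3,7-dimethylisochroman-1-one (CNP0180307.1) | COc1cc2oc(C)cc(=O)c2c(O)c1Cc1c(O)c(C)c(O)c2c1C[C@@H](C)OC2=O | target

## Count and risks

Total steps: 5. Longest linear sequence: 3 steps (step 1, step 3, step 5).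

**Step 4 (C6 versus C8 formylation of eugenin).** The regiochemistry rests on ortho direction by the chelated 5-OH and is not proven for this substrate; a C8 aldehyde or a mixture is possible. The isomer must be assigned on 12 before it is used. Fallback: set out from 11 and iodinate ortho to the free 5-OH (BnMe3N·ICl2, CaCO3, CH2Cl2/MeOH, rt) to give 5-hydroxy-6-iodo-7-methoxy-2-methylchromone F4. Palladium-catalysed reductive carbonylation of F4 (Pd(OAc)2/dppp, CO 1 atm, Et3SiH, Na2CO3, DMF, 80 °C) then comes back to the route at 12. This costs one extra step but replaces a formylation of uncertain orientation by a halogenation/cross-coupling pair.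

**Step 5 (reductive union).** The aldehyde is a hindered, strongly donor-stabilised salicylaldehyde. Attack by C5 of 10 may be slow, and once silane is present the aldehyde can be over-reduced to the 6-methylchromone or the chromone C2=C3 bond reduced. Fallback: set out from 12 and reduce it (NaBH4, MeOH/THF, 0 °C) to 5-hydroxy-6-(hydroxymethyl)-7-methoxy-2-methylchromone F5. Warming F5 with 10 (2 equiv) in hexafluoroisopropanol, or with catalytic TsOH in dioxane at 60 °C, generates the ortho-quinone methide by loss of water. Conjugate addition of C5 of 10 to it comes back to the route at 14. No hydride is present in the bond-forming step, so neither over-reduction nor a second arylation can occur.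

**Step 3 (Diels–Alder/ethylene extrusion).** The cycloreversion needs about 180 °C, and the silyl dienol ether may decompose or transfer silicon before the ynoate is consumed. Fallback: set out from 3, silylated to 6 as before, and use an open-chain diene that aromatises by elimination instead of cycloreversion. Methyl 2-methylacetoacetate with TMSCl/Et3N gives methyl 2-methyl-3-(trimethylsilyloxy)but-2-enoate F1. LDA then TMSCl (THF, −78 °C) converts F1 into 1-methoxy-2-methyl-1,3-bis(trimethylsilyloxy)buta-1,3-diene F2. Diels–Alder reaction of F2 with 6 (PhMe, 110 °C) gives ethyl 6-methoxy-5-methyl-4,6-bis(trimethylsilyloxy)-2-[(2R)-2-(trimethylsilyloxy)propyl]cyclohexa-1,4-diene-1-carboxylate F3. Acid work-up of F3 removes methanol and the silyl groups and comes back to the route at 9, which lactonises to 10 as in step 3.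

## Further compounds

F1 | step 3 | methyl 2-methyl-3-(trimethylsilyloxy)but-2-enoate | COC(=O)C(C)=C(C)O[Si](C)(C)C
F2 | step 3 | 1-methoxy-2-methyl-1,3-bis(trimethylsilyloxy)buta-1,3-diene | COC(O[Si](C)(C)C)=C(C)C(=C)O[Si](C)(C)C
F3 | step 3 | ethyl 6-methoxy-5-methyl-4,6-bis(trimethylsilyloxy)-2-[(2R)-2-(trimethylsilyloxy)propyl]cyclohexa-1,4-diene-1-carboxylate | CCOC(=O)C1=C(C[C@@H](C)O[Si](C)(C)C)CC(O[Si](C)(C)C)=C(C)C1(OC)O[Si](C)(C)C
F4 | step 4 | 5-hydroxy-6-iodo-7-methoxy-2-methylchromone | COc1cc2oc(C)cc(=O)c2c(O)c1I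
F5 | step 5 | 5-hydroxy-6-(hydroxymethyl)-7-methoxy-2-methylchromone | COc1cc2oc(C)cc(=O)c2c(O)c1CO
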